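**Assumptions (remarks on the chemistry)**
- 5,7-Dihydroxy-4H-chromen-4-one (1) is treated as a purchasable catalogue compound.
- The (S)-configured biaryl bisphosphine is assumed to give the (S)-flavanone, by transfer of the facial model known for cyclic enones (the CIP priorities at the β-carbon map without change of descriptor). Should the antipode form, the (R)-ligand is used.
- Abbreviations: MeO-F12-BIPHEP = 2,2'-bis[bis(3,4,5-trifluorophenyl)phosphino]-6,6'-dimethoxy-1,1'-biphenyl; fod = 6,6,7,7,8,8,8-heptafluoro-2,2-dimethyloctane-3,5-dionate; DIAD = diisopropyl azodicarboxylate.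

## The problem

The target 10 is (2S)-5,7-dihydroxy-4'-methoxy-8-prenylflavanone. A benzene ring A carrying three oxygens (O5, O7, O1) and a prenyl group at C8 is fused to a dihydropyranone ring C, which bears the 4-methoxyphenyl ring B at C2. Closing the rings is easy; the difficulty is two selectivity problems on a small, sensitive molecule.

First, C2 is the only stereocentre, so nothing in the molecule can control it, and it is labile. It is benzylic to an electron-rich ring and β to the C4 ketone with O1 as leaving group, so base opens ring C by retro-oxa-Michael reaction to an achiral 2'-hydroxychalcone. Second, C6 and C8 of ring A are both flanked by two oxygens and are almost equally nucleophilic. In any open-chain precursor the two oxygens ortho to the acyl group are interchangeable, so "8-prenyl" and "6-prenyl" differ only in which oxygen closes ring C. Third, the prenyl alkene does not survive hydrogenation, strong acid (cyclisation onto O7) or electrophilic reagents, and the free phenols limit oxidants and bases.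

The feature that makes the key step possible is that C2 carries only H, O1 and ring B, and C3 is an unsubstituted CH2 next to the C4 ketone. C2 is therefore the β-carbon of the O1–C2=C3–C4=O enone of a 4H-chromen-4-one, and ring B can be delivered to it by a chiral catalyst when ring C is already closed. A second feature serves the regiochemistry: O5 is chelated to C4=O (and so distinguishable from O7), C6 is ortho and C8 is para to it, so two consecutive [3,3] shifts can carry a prenyl group from O5 to C8.

## Retrosynthesis

**10 from 9 (O7–Si bond).** The last operation is removal of a triisopropylsilyl group from O7. A silyl ether is chosen because it leaves under buffered fluoride, conditions that are neither basic enough to open ring C nor acidic enough to cyclise the prenyl group onto O7.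

**9 from 6 (C8–prenyl bond cut, prenyl returned to O5).** The C8–CH2 bond is disconnected and the prenyl group is placed on O5 as an ether. Direct C-prenylation of ring A would have to choose between C6, C8 and the oxygens, and cross-coupling would need a C8-selective halogenation that the equally activated C6 does not allow. Precursor 6 carries the prenyl group on the one oxygen that chelation makes unique. The forward reaction is a europium-catalysed Claisen–Cope relay through dienones 7 and 8. It must run to completion (C6, then C8) below the temperature at which C2 is endangered. The prenyl group thus enters as the protecting group of O5 and ends as the C8 substituent, leaving O5 free.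

**6 from 4 and 5 (C2–C1' bond).** The bond between C2 and ring B is cut, giving the flat, achiral chromone 4 and 4-methoxyphenylboronic acid 5. This is preferred to the O1–C2 cut (chalcone closure) because ring C stays closed: O1 is fixed on its carbon of ring A, and the reversible ring closure that racemises flavanones is never used to make the stereocentre. It is preferred to C2–C3 or C4–C4a cuts because those need a chiral benzylic ether made beforehand. The precursor is much simpler than the product: no stereocentre, and ring B comes from a commercial reagent. The forward reaction must select one face of C2=C3, add 1,4 and not 1,2, tolerate the prenyl and silyl ethers, and run without base.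

**4 from 2 and 3; 2 from 1 (O5–C and O7–Si bonds).** The prenyl ether is made from 3-methylbut-2-en-1-ol 3 by Mitsunobu etherification of the chelated 5-OH of 2. The silyl ether 2 comes from selective silylation of the non-chelated 7-OH of 5,7-dihydroxychromone 1. The hydrogen bond from O5–H to C4=O is the only differentiating element needed.

## Roads not taken

**Alternative 1:** Cut O1–C2 (the most obvious cut).
- Forward: C-prenylation of 2,4,6-trihydroxyacetophenone to 1-[2,4,6-trihydroxy-3-(3-methylbut-2-enyl)phenyl]ethanone A1, Claisen–Schmidt condensation with 4-methoxybenzaldehyde to chalcone A2, then 6-endo oxa-Michael closure.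
- Why not: A2 has two hydroxyls ortho to the acyl group. Closure through the one next to the prenyl group gives 10, and closure through the other gives the 6-prenyl isomer A3; nothing in A2 favours the more hindered oxygen. The closure is reversible, so it delivers a thermodynamic mixture, and the same reversibility racemises C2. Enantioselective catalysts for this closure rely on an extra activating group at the α-carbon that must be added and removed. The C-prenylation leading to A1 is itself unselective.
- The chosen plan closes ring C before C2 exists and never passes through a chalcone.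

**Alternative 2:** Cut ring A (C4a–C5 and C8–C8a) and build it last.
- Forward: catalytic asymmetric hetero-Diels–Alder reaction of 4-methoxybenzaldehyde with 1-methoxy-3-(trimethylsilyloxy)buta-1,3-diene to (S)-2-(4-methoxyphenyl)-2,3-dihydro-4H-pyran-4-one A4, bromination at C5 to A5, then Diels–Alder reaction with 1-methoxy-7-methyl-1,3-bis(trimethylsilyloxy)octa-1,3,6-triene A6 and loss of HBr and methanol to give 10 directly.
- Attraction: no protecting groups, and the prenyl position is fixed by the diene.
- Why not: the C5=C6 bond of A5 is a push-pull alkene (vinylogous ester) and a poor dienophile. The Lewis acid needed to activate it would ionise the C2–O1 bond, which is benzylic to a 4-methoxyphenyl ring. The plan also spends its key step on ring A, the cheap half of the molecule.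

**Alternative 3:** Cut C2–C3.
- Forward: 2-(4-methoxyphenyl)-5-(3-methylbut-2-enyloxy)-7-(triisopropylsilyloxy)-4H-1,3-benzodioxin-4-one A7 (from a salicylic acid and 4-methoxybenzaldehyde) is methylenated with Cp2TiMe2 to enol acetal A8. A Lewis acid then induces a Petasis–Ferrier rearrangement (ionisation to an aryloxycarbenium ion and a tethered enolate, 6-endo recombination) to 6.
- Attraction: C2 passes through a planar cation, so the step could in principle be stereoconvergent.
- Why not: enantiocontrol would need a chiral acid to govern a tethered ion pair, which is not established on benzo-fused acetals. A Lewis acid strong enough to ionise the acetal also ionises the O5-prenyl ether. A7 needs the same O5/O7 differentiation plus a methylenation, so the route is longer with no gain.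

Key step: step 3

## Route

**Step 1**
Reactants: 1 5,7-dihydroxy-4H-chromen-4-one
Product: 2 5-hydroxy-7-(triisopropylsilyloxy)-4H-chromen-4-one
Conditions: iPr3SiCl (1.05 equiv), imidazole, DMF, 0 °C to rt
Reagents that add atoms: triisopropylsilyl chloride, CC(C)[Si](Cl)(C(C)C)C(C)C
Why: Chelation-controlled selective O-silylation; O5–H is locked in a hydrogen bond to the C4 carbonyl and is far less nucleophilic than the acidic O7–H, so one equivalent of silyl chloride should react at O7 only.

**Step 2**
Reactants: 2 5-hydroxy-7-(triisopropylsilyloxy)-4H-chromen-4-one; 3 3-methylbut-2-en-1-ol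
Product: 4 5-(3-methylbut-2-enyloxy)-7-(triisopropylsilyloxy)-4H-chromen-4-one
Conditions: PPh3, DIAD, THF, 0 °C to rt
Reagents that add atoms: none
Why: Mitsunobu etherification; the chelated 5-OH is acidic enough to protonate the betaine and is alkylated at the primary carbon of the activated alcohol (SN2), under neutral conditions that spare the aryl silyl ether; this etherification is established on chelated 5-hydroxy flavonoids.

**Step 3**
Reactants: 4 5-(3-methylbut-2-enyloxy)-7-(triisopropylsilyloxy)-4H-chromen-4-one; 5 4-methoxyphenylboronic acid
Product: 6 (S)-2-(4-methoxyphenyl)-5-(3-methylbut-2-enyloxy)-7-(triisopropylsilyloxy)chroman-4-one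
Conditions: [Rh(OH)(cod)]2 (cat.), (S)-MeO-F12-BIPHEP (cat.), toluene/H2O, 30 °C
Reagents that add atoms: none
Why: The closest known reaction type is the Hayashi–Miyaura asymmetric 1,4-addition, which is established on chromones with electron-poor biaryl bisphosphines. Transmetalation from boron gives an aryl complex of monovalent rhodium, the C2=C3 bond of 4 coordinates, and migratory insertion places the aryl group on C2 and rhodium on C3 as an oxa-π-allyl enolate, which water protonates at C3 to release 6 and the hydroxo-rhodium species. No ring is closed: ring C is already in place, so O1 cannot end up on the wrong carbon of ring A and no chalcone is formed. The only new stereocentre, C2, is set by the catalyst, whose (S)-ligand should differentiate the faces of the planar enone and deliver the aryl group to the face that gives the S configuration. The step needs 1,4- over 1,2-addition, which the weakly donating fluorinated phosphine and the O5 ether flanking the C4 carbonyl should secure. It needs protonation to outrun β-oxygen elimination of the enolate, which the aqueous medium should secure, and it needs the prenyl ether to stay inert, as a trisubstituted alkene that binds rhodium poorly should. No base beyond the catalytic hydroxo complex is present, so 6 should not racemise by retro-oxa-Michael opening.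

**Step 4**
Reactants: 6 (S)-2-(4-methoxyphenyl)-5-(3-methylbut-2-enyloxy)-7-(triisopropylsilyloxy)chroman-4-one
Product: 9 (S)-5-hydroxy-2-(4-methoxyphenyl)-8-(3-methylbut-2-enyl)-7-(triisopropylsilyloxy)chroman-4-one, via C6 ortho-dienone 7 (not isolated), via C8 para-dienone 8 (not isolated)
Conditions: Eu(fod)3 (10 mol %), NaHCO3, CHCl3, 60 °C
Reagents that add atoms: none
Why: Europium-catalysed aromatic Claisen–Cope cascade, known on 5-O-prenyl flavanones; trivalent europium chelated between C4=O and O5 triggers the [3,3] shift of the allyl aryl ether to C6 (dienone 7, 1,1-dimethylallyl group), a second [3,3] (Cope) shift through C7=C8 carries the group to C8 with the normal prenyl connectivity (8), and enolisation to the chelated 5-phenol makes the sequence irreversible. C8 is the only position para to O5, so the regiochemistry is fixed by the mechanism, and in the absence of base or protic acid C2 should keep its configuration.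

**Step 5**
Reactants: 9 (S)-5-hydroxy-2-(4-methoxyphenyl)-8-(3-methylbut-2-enyl)-7-(triisopropylsilyloxy)chroman-4-one
Product: 10 (S)-5,7-dihydroxy-2-(4-methoxyphenyl)-8-(3-methylbut-2-enyl)chroman-4-one
Conditions: Bu4NF, AcOH (1:1), THF, 0 °C
Reagents that add atoms: none
Why: Fluoride-induced cleavage of the aryl silyl ether, driven by Si–F bond formation; acetic acid buffers the fluoride so that neither phenoxide-triggered retro-oxa-Michael opening at C2 nor acid-promoted cyclisation of the prenyl group onto O7 should occur.

## Compound list

1 | 5,7-dihydroxy-4H-chromen-4-one | O=c1ccoc2cc(O)cc(O)c12 | starting material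
2 | 5-hydroxy-7-(triisopropylsilyloxy)-4H-chromen-4-one | O=c1ccoc2cc(O[Si](C(C)C)(C(C)C)C(C)C)cc(O)c12 | intermediate
3 | 3-methylbut-2-en-1-ol | CC(C)=CCO | starting material
4 | 5-(3-methylbut-2-enyloxy)-7-(triisopropylsilyloxy)-4H-chromen-4-one | O=c1ccoc2cc(O[Si](C(C)C)(C(C)C)C(C)C)cc(OCC=C(C)C)c12 | intermediate
5 | 4-methoxyphenylboronic acid | COc1ccc(B(O)O)cc1 | starting material
6 | (S)-2-(4-methoxyphenyl)-5-(3-methylbut-2-enyloxy)-7-(triisopropylsilyloxy)chroman-4-one | COc1ccc([C@@H]2CC(=O)c3c(OCC=C(C)C)cc(O[Si](C(C)C)(C(C)C)C(C)C)cc3O2)cc1 | intermediate
7 | (2S)-2-(4-methoxyphenyl)-6-(2-methylbut-3-en-2-yl)-7-(triisopropylsilyloxy)-2,3-dihydro-4H-chromene-4,5(6H)-dione (both C6 epimers, not isolated) | COc1ccc([C@@H]2CC(=O)C3=C(O2)C=C(O[Si](C(C)C)(C(C)C)C(C)C)C(C(C)(C)C=C)C3=O)cc1 | intermediate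
8 | (2S)-2-(4-methoxyphenyl)-8-(3-methylbut-2-enyl)-7-(triisopropylsilyloxy)-2,3-dihydro-4H-chromene-4,5(8H)-dione (both C8 epimers, not isolated) | COc1ccc([C@@H]2CC(=O)C3=C(O2)C(CC=C(C)C)C(O[Si](C(C)C)(C(C)C)C(C)C)=CC3=O)cc1 | intermediate
9 | (S)-5-hydroxy-2-(4-methoxyphenyl)-8-(3-methylbut-2-enyl)-7-(triisopropylsilyloxy)chroman-4-one | COc1ccc([C@@H]2CC(=O)c3c(O)cc(O[Si](C(C)C)(C(C)C)C(C)C)c(CC=C(C)C)c3O2)cc1 | intermediate
10 | (S)-5,7-dihydroxy-2-(4-methoxyphenyl)-8-(3-methylbut-2-enyl)chroman-4-one | COc1ccc([C@@H]2CC(=O)c3c(O)cc(O)c(CC=C(C)C)c3O2)cc1 | target

## Step count and least certain steps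

Total step count: 5. Longest linear sequence: 5 steps (from 1).

**Step 3 (key step).**
- Risk: low turnover, because the C4 carbonyl of 4 is deactivated by the two oxygen donors on ring A. Forcing the reaction could bring poor facial selectivity, protodeboronation of the electron-rich boronic acid and a second (1,2) arylation.
- Fallback (sets out from 4, returns at 6): make the stereocentre by a stereoconvergent reduction in place of an enantioselective C–C bond formation. Chromone 4 would be arylated with 5 without enantiocontrol, using a cationic catalyst of divalent palladium (Pd(OCOCF3)2, 2,2'-bipyridine, aqueous AcOH, 60 °C) that can be driven hard because no selectivity is asked of it. This gives racemic 2-(4-methoxyphenyl)-5-(3-methylbut-2-enyloxy)-7-(triisopropylsilyloxy)chroman-4-one F1. Asymmetric transfer hydrogenation under dynamic kinetic resolution (RuCl[(S,S)-TsDPEN](p-cymene), HCO2H, DBU, MeCN, 40 °C) would then use the lability of C2. The base equilibrates the enantiomers of F1 through the ring-opened chalcone phenoxide, while the catalyst of divalent ruthenium reduces only one of them. The expected product is (2S,4S)-2-(4-methoxyphenyl)-5-(3-methylbut-2-enyloxy)-7-(triisopropylsilyloxy)chroman-4-ol F2 (2,4-cis). Oxidation of the benzylic alcohol with Dess–Martin periodinane and NaHCO3 in CH2Cl2 would return 6.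

**Step 4.**
- Risk: arrest of the cascade after the first shift (tautomerisation of 7 to the C6 phenol), ionisation of the allylic C–O bond by the Lewis acid with loss of the prenyl group, and slow opening of ring C at C2 if the temperature has to be raised.
- Fallback (sets out from 4, returns at 9): move the relay in front of the stereocentre. Chromone 4, which is flat, achiral and thermally robust, would be rearranged under forcing conditions that a flavanone could not bear (Eu(fod)3 in PhCl at 85 °C, or N,N-diethylaniline at 190 °C) to 5-hydroxy-8-(3-methylbut-2-enyl)-7-(triisopropylsilyloxy)-4H-chromen-4-one F3. Arylation of F3 with 5 under the conditions of step 3 would give 9 directly, so the stereocentre would never see the rearrangement.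

**Step 5.**
- Risk: opening of ring C if the fluoride acts as a base on the 5-hydroxyflavanone (loss of enantiomeric purity). Cleavage of the silyl ether may also be slow because it is flanked by the C8 prenyl group, which would invite harsher conditions.
- Fallback (sets out from 6, returns at 10): put the deprotection before the rearrangement so that the last step is a neutral isomerisation. Ether 6, which has no free 5-OH and an unhindered silyl ether, would be desilylated (Bu4NF, AcOH, THF, 0 °C) to (S)-7-hydroxy-2-(4-methoxyphenyl)-5-(3-methylbut-2-enyloxy)chroman-4-one F4. The Claisen–Cope relay of step 4 on F4 would give 10 with no reagent exposure after the prenyl group and the 5-OH are in place.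

## Further compounds

F1 | step 3 | racemic 2-(4-methoxyphenyl)-5-(3-methylbut-2-enyloxy)-7-(triisopropylsilyloxy)chroman-4-one | COc1ccc(C2CC(=O)c3c(OCC=C(C)C)cc(O[Si](C(C)C)(C(C)C)C(C)C)cc3O2)cc1
F2 | step 3 | (2S,4S)-2-(4-methoxyphenyl)-5-(3-methylbut-2-enyloxy)-7-(triisopropylsilyloxy)chroman-4-ol | COc1ccc([C@@H]2C[C@H](O)c3c(OCC=C(C)C)cc(O[Si](C(C)C)(C(C)C)C(C)C)cc3O2)cc1
F3 | step 4 | 5-hydroxy-8-(3-methylbut-2-enyl)-7-(triisopropylsilyloxy)-4H-chromen-4-one | O=c1ccoc2c(CC=C(C)C)c(O[Si](C(C)C)(C(C)C)C(C)C)cc(O)c12
F4 | step 5 | (S)-7-hydroxy-2-(4-methoxyphenyl)-5-(3-methylbut-2-enyloxy)chroman-4-one | COc1ccc([C@@H]2CC(=O)c3c(OCC=C(C)C)cc(O)cc3O2)cc1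
A1 | alternative 1 | 1-[2,4,6-trihydroxy-3-(3-methylbut-2-enyl)phenyl]ethanone | CC(=O)c1c(O)cc(O)c(CC=C(C)C)c1O
A2 | alternative 1 | (E)-3-(4-methoxyphenyl)-1-[2,4,6-trihydroxy-3-(3-methylbut-2-enyl)phenyl]prop-2-en-1-one | COc1ccc(/C=C/C(=O)c2c(O)cc(O)c(CC=C(C)C)c2O)cc1
A3 | alternative 1 | 5,7-dihydroxy-2-(4-methoxyphenyl)-6-(3-methylbut-2-enyl)chroman-4-one (racemic) | COc1ccc(C2CC(=O)c3c(O)c(CC=C(C)C)c(O)cc3O2)cc1
A4 | alternative 2 | (S)-2-(4-methoxyphenyl)-2,3-dihydro-4H-pyran-4-one | COc1ccc([C@@H]2CC(=O)C=CO2)cc1
A5 | alternative 2 | (S)-5-bromo-2-(4-methoxyphenyl)-2,3-dihydro-4H-pyran-4-one | COc1ccc([C@@H]2CC(=O)C(Br)=CO2)cc1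
A6 | alternative 2 | 1-methoxy-7-methyl-1,3-bis(trimethylsilyloxy)octa-1,3,6-triene | COC(O[Si](C)(C)C)=CC(O[Si](C)(C)C)=CCC=C(C)C
A7 | alternative 3 | 2-(4-methoxyphenyl)-5-(3-methylbut-2-enyloxy)-7-(triisopropylsilyloxy)-4H-1,3-benzodioxin-4-one (racemic) | COc1ccc(C2OC(=O)c3c(OCC=C(C)C)cc(O[Si](C(C)C)(C(C)C)C(C)C)cc3O2)cc1
A8 | alternative 3 | 2-(4-methoxyphenyl)-4-methylene-5-(3-methylbut-2-enyloxy)-7-(triisopropylsilyloxy)-4H-1,3-benzodioxine (racemic) | COc1ccc(C2OC(=C)c3c(OCC=C(C)C)cc(O[Si](C(C)C)(C(C)C)C(C)C)cc3O2)cc1
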